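(The constants were drawn at random within sensible limits; what happens was integrated by code.)

You cannot spend the same nucleophile twice: each unit used up goes either to the electrophile or to another nucleophile.

| flask | electrophile | nucleophile | gas | time |
|---|---|---|---|---|
| north | 1.2 M | 0.950 equiv | 73 mM (held) | 25 min |
| east | 1.2 M | 1.40 equiv | 73 mM (held) | 25 min |

* part of the electrophile that has reacted at the end, north
* part of the electrophile that has reacted at the end, east
* what raising the equivalents of nucleophile from its lowest to its highest value here does to the part of the electrophile that has reacted (changes below 5 percentage points count as none) (it rises / no change / it falls)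

    electrophile + nucleophile → acid set free + target (k1 = 0.057 L mol⁻¹ min⁻¹)
    nucleophile + acid set free ⇌ protonated nucleophile, settled at all times (K2 = 260 L mol⁻¹)
    acid set free + free base ⇌ salt of the base, settled at all times (K3 = 11000 L mol⁻¹)
    gas ⇌ free base, rate k4*(csat - [free base]) (k4 = 1.5 min⁻¹, csat = 73 mM)
    electrophile + acid set free → side product (k5 = 0.95 L mol⁻¹ min⁻¹)
    2 nucleophile → self-condensation product (k6 = 0.028 L mol⁻¹ min⁻¹)

Write a for the fraction of electrophile left, e for the nucleophile charged per electrophile, and n for the nucleophile not yet used up on that same scale. What shares out the nucleophile is the split, a selectivity factor: the rate constant of self-condensation, doubled for the two that go each time, over that of the main step, 0.982. The two are close, so I round the split to one, and the nucleophile then follows a ledger with no clock in it: n = a(e + ln a).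

The clock comes from the slowness s, the minutes per whole charge of electrophile, which is one over κan, with κ = 0.0684 min⁻¹.

North, at a = 1, 0.800, 0.600: s = 15.4 min, 31.4 min, 92.5 min.

East, at a = 1, 0.750, 0.5: s = 10.4 min, 23.4 min, 82.7 min.

Weigh the stations of each row 1, 4, 1, divide by 6 and multiply by the width of the row. North reaches its last station at 15.6 min and east at 15.6 min. Stepping on at the last slowness, north comes to a = 0.498 and east to a = 0.386. Averaging the slowness at both ends of that stretch, I get 45.8 % reacted in north and 56.3 % in east, so it rises.

The correction I leave out is the acid. Taking free base at its saturation value 73 mM, and the acid from half the electrophile as salt of the base, protonated nucleophile stands at 0.194 of the free nucleophile. I take my figures as good to a few points.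

The forecast says 47 % (43 % to 52 %) for north and 59 % (54 % to 64 %) for east, both higher than mine, and it rises, since “the extra nucleophile still carries more electrophile through”.

The simulation gives 47.4 % for north and 58.2 % for east: it rises, by 11 percentage points.

Put the electrophile left into the ledger, with the split as it stands. East, at 42 % left, comes to 16.2 % of its nucleophile not used up, and the flask holds 16 % free, or 19.7 % with the protonated nucleophile counted. The neighbour flask, like east but charged with 2.40 equiv, reacts 72.4 % of its electrophile in the same time and has 28 % left. The ledger gives it 13.2 % of its nucleophile not used up, and the neighbour flask holds 14 % free, or 17.6 % with the protonated nucleophile counted.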